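The dioxane ring (ring B) is cut at C7–C8 and at the bond from C8 to the ring oxygen para to the stilbene arm. The feature exploited is the O–C7(aryl)–C8(C9)–O edge of ring B: without C8, C7 is simply a syringaldehyde acetal carbon held by both catechol oxygens, and C8 with C9 is ethyl diazoacetate. The key step inserts this CH(CO2Et) unit into the benzodioxole under a chiral scandium Lewis acid, enlarging the five-membered acetal to the six-membered dioxane and setting C7 and C8 in one operation. Its precursor is the racemic 2-aryl-1,3-benzodioxole made from O-silylated syringaldehyde and methyl 3,4-dihydroxybenzoate, whose para ester later becomes the stilbene arm.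

Key step: step 3

Remark: lignan numbering is used (C7 benzylic, C8 bearing C9); the sense of induction of the scandium–pybox ion pair cannot be predicted, so Ph-pybox stands for whichever ligand antipode delivers 3R.

Step 1
Reactants: 1 syringaldehyde
Product: 2 3,5-dimethoxy-4-(triisopropylsilyloxy)benzaldehyde
Conditions: TIPSCl, imidazole, DMAP (cat.), DMF, rt
Reagents that add atoms: triisopropylsilyl chloride, CC(C)[Si](Cl)(C(C)C)C(C)C
Why: Imidazole-promoted O-silylation of the acidic phenol (silyl ether formation) installs a bulky TIPS group that should survive the acid, hydride and base of the later steps.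

Step 2
Reactants: 2 3,5-dimethoxy-4-(triisopropylsilyloxy)benzaldehyde; 3 methyl 3,4-dihydroxybenzoate
Product: 5 methyl 2-[3,5-dimethoxy-4-(triisopropylsilyloxy)phenyl]-1,3-benzodioxole-5-carboxylate (racemic), via dimethyl acetal 4 (not isolated)
Conditions: HC(OMe)3, PPTS (cat.), MeOH, 50 °C; evaporate; then 3, PPTS (cat.), toluene, reflux, MeOH distilled off
Reagents that add atoms: none
Why: Acid-catalysed acetalisation with trimethyl orthoformate followed by transacetalisation with the catechol, driven by removal of methanol, should close the five-membered 1,3-benzodioxole, whose racemic acetal carbon is of no consequence because step 3 ionises it.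

Step 3
Reactants: 5 methyl 2-[3,5-dimethoxy-4-(triisopropylsilyloxy)phenyl]-1,3-benzodioxole-5-carboxylate (racemic); 6 ethyl diazoacetate
Product: 8 2-ethyl 6-methyl (2S,3R)-3-[3,5-dimethoxy-4-(triisopropylsilyloxy)phenyl]-2,3-dihydro-1,4-benzodioxine-2,6-dicarboxylate (trans), via cis diester 7 (not isolated)
Conditions: Sc(OTf)3 (10 mol %), Ph-pybox (12 mol %, the enantiomer that delivers 3R), CH2Cl2, −40 °C, slow addition of 6; Et3N quench at −40 °C; then DBU (0.3 equiv), 0 °C
Reagents that add atoms: none
Why: Proposed new method: the trivalent scandium–pybox Lewis acid should ionise the acetal C–O bond to the oxygen para to the ester (the better aryloxide leaving group, while the more electron-rich meta oxygen stays on the cation), so both enantiomers of 5 converge on one planar p-silyloxyaryl oxocarbenium ion tethered to the scandium-bound phenoxide; the nucleophilic carbon of 6 then adds to C7 (C7–C8 bond) and the phenoxide displaces N2 from the resulting α-diazonium ester (C8–O bond). The closest known chemistry is the Lewis acid-promoted formal insertion of diazo esters into acetal C–O bonds, scandium triflate-catalysed Roskamp-type additions of diazo esters, and carbenoid ring expansion of 2-aryl-1,3-dioxolanes to 1,4-dioxanes. Ring B closes by a 6-exo-tet SN2 displacement of dinitrogen at C8 by the ortho-tethered phenoxide, which has to outrun 1,2-hydride or aryl migration; low temperature and slow addition of 6 favour the intramolecular path. C7 is set by the chiral ligand sphere held on the tethered phenoxide, which should shield one face of the oxocarbenium ion in the contact ion pair. C8 is set relative to C7 by thermodynamics: after the Lewis acid is quenched cold (so that C7 cannot re-ionise and relay the wrong centre), catalytic DBU epimerises any cis diester 7 at the acidic α-ester position to the diequatorial trans diester 8. The selectivity the step needs is the regioselectivity of ionisation, which the para ester of 5 secures, while ester and silyl ether (in place of aldehyde or free phenol) keep 6 from reacting elsewhere.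

Step 4
Reactants: 8 2-ethyl 6-methyl (2S,3R)-3-[3,5-dimethoxy-4-(triisopropylsilyloxy)phenyl]-2,3-dihydro-1,4-benzodioxine-2,6-dicarboxylate
Product: 9 [(2R,3R)-3-[3,5-dimethoxy-4-(triisopropylsilyloxy)phenyl]-2-(hydroxymethyl)-2,3-dihydro-1,4-benzodioxin-6-yl]methanol
Conditions: LiAlH4, THF, 0 °C; EtOAc, then aq. KNaC4H4O6 work-up
Reagents that add atoms: none
Why: Hydride reduction of both esters to primary alcohols should leave the hindered aryl silyl ether and both stereocentres untouched (the descriptor at C2 changes to R only through the priority rules), and from here C8 can no longer epimerise.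

Step 5
Reactants: 9 [(2R,3R)-3-[3,5-dimethoxy-4-(triisopropylsilyloxy)phenyl]-2-(hydroxymethyl)-2,3-dihydro-1,4-benzodioxin-6-yl]methanol
Product: 10 (2R,3R)-3-[3,5-dimethoxy-4-(triisopropylsilyloxy)phenyl]-2-(hydroxymethyl)-2,3-dihydro-1,4-benzodioxine-6-carbaldehyde
Conditions: MnO2 (activated, excess), CH2Cl2, rt
Reagents that add atoms: none
Why: Activated MnO2 should oxidise only the benzylic alcohol to the aldehyde and spare the aliphatic C9 alcohol (chemoselective benzylic oxidation).

Step 6
Reactants: 11 methyl 3,5-dihydroxybenzoate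
Product: 12 methyl 3,5-bis(triisopropylsilyloxy)benzoate
Conditions: TIPSCl, imidazole, DMF, rt
Reagents that add atoms: triisopropylsilyl chloride, CC(C)[Si](Cl)(C(C)C)C(C)C
Why: Double O-silylation of the unhindered resorcinol hydroxyls (silyl ether formation) gives the same protecting group as on the syringyl ring, so that one fluoride step frees all three phenols at the end.

Step 7
Reactants: 12 methyl 3,5-bis(triisopropylsilyloxy)benzoate
Product: 13 [3,5-bis(triisopropylsilyloxy)phenyl]methanol
Conditions: LiAlH4, THF, 0 °C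
Reagents that add atoms: none
Why: Hydride reduction of the aryl ester to the benzylic alcohol is routine and should not touch aryl TIPS ethers at 0 °C.

Step 8
Reactants: 13 [3,5-bis(triisopropylsilyloxy)phenyl]methanol
Product: 14 1-(bromomethyl)-3,5-bis(triisopropylsilyloxy)benzene
Conditions: CBr4, PPh3, CH2Cl2, 0 °C
Reagents that add atoms: carbon tetrabromide, BrC(Br)(Br)Br
Why: The Appel reaction converts the benzylic alcohol to the bromide under neutral conditions that should leave the silyl ethers intact.

Step 9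
Reactants: 14 1-(bromomethyl)-3,5-bis(triisopropylsilyloxy)benzene
Product: 15 diethyl {[3,5-bis(triisopropylsilyloxy)phenyl]methyl}phosphonate
Conditions: P(OEt)3 (neat), 130 °C
Reagents that add atoms: triethyl phosphite, CCOP(OCC)OCC
Why: The Michaelis–Arbuzov reaction of a primary benzylic bromide with triethyl phosphite is reliable, and expulsion of volatile bromoethane drives it.

Step 10
Reactants: 10 (2R,3R)-3-[3,5-dimethoxy-4-(triisopropylsilyloxy)phenyl]-2-(hydroxymethyl)-2,3-dihydro-1,4-benzodioxine-6-carbaldehyde; 15 diethyl {[3,5-bis(triisopropylsilyloxy)phenyl]methyl}phosphonate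
Product: 16 [(2R,3R)-6-{(E)-2-[3,5-bis(triisopropylsilyloxy)phenyl]ethenyl}-3-[3,5-dimethoxy-4-(triisopropylsilyloxy)phenyl]-2,3-dihydro-1,4-benzodioxin-2-yl]methanol
Conditions: 15 (2.2 equiv), NaN(SiMe3)2 (2.2 equiv), THF, 0 °C; then 10, 0 °C to rt
Reagents that add atoms: none
Why: The semi-stabilised benzylic phosphonate anion should add to the aryl aldehyde and collapse to the (E)-stilbene (Horner–Wadsworth–Emmons olefination), with the second equivalent of anion covering the free C9 hydroxyl and the non-nucleophilic amide base sparing the aryl silyl ethers.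

Step 11
Reactants: 16 [(2R,3R)-6-{(E)-2-[3,5-bis(triisopropylsilyloxy)phenyl]ethenyl}-3-[3,5-dimethoxy-4-(triisopropylsilyloxy)phenyl]-2,3-dihydro-1,4-benzodioxin-2-yl]methanol
Product: 17 5-{(E)-2-[(2R,3R)-3-(4-hydroxy-3,5-dimethoxyphenyl)-2-(hydroxymethyl)-2,3-dihydro-1,4-benzodioxin-6-yl]ethenyl}benzene-1,3-diol
Conditions: Bu4NF, AcOH, THF, 0 °C, under argon, in the dark
Reagents that add atoms: none
Why: Fluoride should cleave the three aryl Si–O bonds (desilylation), and the acetic acid buffer keeps the liberated para-phenol protonated so that C7 is not epimerised through a quinone methide.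

Compound list
1 | syringaldehyde (4-hydroxy-3,5-dimethoxybenzaldehyde) | COc1cc(C=O)cc(OC)c1O | starting material
2 | 3,5-dimethoxy-4-(triisopropylsilyloxy)benzaldehyde | COc1cc(C=O)cc(OC)c1O[Si](C(C)C)(C(C)C)C(C)C | intermediate
3 | methyl 3,4-dihydroxybenzoate | COC(=O)c1ccc(O)c(O)c1 | starting material
4 | [4-(dimethoxymethyl)-2,6-dimethoxyphenoxy]triisopropylsilane (dimethyl acetal of 2, not isolated) | COC(OC)c1cc(OC)c(O[Si](C(C)C)(C(C)C)C(C)C)c(OC)c1 | intermediate
5 | methyl 2-[3,5-dimethoxy-4-(triisopropylsilyloxy)phenyl]-1,3-benzodioxole-5-carboxylate, racemic | COC(=O)c1ccc2OC(c3cc(OC)c(O[Si](C(C)C)(C(C)C)C(C)C)c(OC)c3)Oc2c1 | intermediate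
6 | ethyl diazoacetate | CCOC(=O)C=[N+]=[N-] | starting material
7 | 2-ethyl 6-methyl (2R,3R)-3-[3,5-dimethoxy-4-(triisopropylsilyloxy)phenyl]-2,3-dihydro-1,4-benzodioxine-2,6-dicarboxylate (cis, the C2 epimer of 8; converged to 8 in the flask, not isolated) | COc1cc([C@H]2Oc3cc(C(=O)OC)ccc3O[C@H]2C(=O)OCC)cc(OC)c1O[Si](C(C)C)(C(C)C)C(C)C | intermediate
8 | 2-ethyl 6-methyl (2S,3R)-3-[3,5-dimethoxy-4-(triisopropylsilyloxy)phenyl]-2,3-dihydro-1,4-benzodioxine-2,6-dicarboxylate (trans) | COc1cc([C@H]2Oc3cc(C(=O)OC)ccc3O[C@@H]2C(=O)OCC)cc(OC)c1O[Si](C(C)C)(C(C)C)C(C)C | intermediate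
9 | [(2R,3R)-3-[3,5-dimethoxy-4-(triisopropylsilyloxy)phenyl]-2-(hydroxymethyl)-2,3-dihydro-1,4-benzodioxin-6-yl]methanol (trans) | COc1cc([C@H]2Oc3cc(CO)ccc3O[C@@H]2CO)cc(OC)c1O[Si](C(C)C)(C(C)C)C(C)C | intermediate
10 | (2R,3R)-3-[3,5-dimethoxy-4-(triisopropylsilyloxy)phenyl]-2-(hydroxymethyl)-2,3-dihydro-1,4-benzodioxine-6-carbaldehyde (trans) | COc1cc([C@H]2Oc3cc(C=O)ccc3O[C@@H]2CO)cc(OC)c1O[Si](C(C)C)(C(C)C)C(C)C | intermediate
11 | methyl 3,5-dihydroxybenzoate | COC(=O)c1cc(O)cc(O)c1 | starting material
12 | methyl 3,5-bis(triisopropylsilyloxy)benzoate | COC(=O)c1cc(O[Si](C(C)C)(C(C)C)C(C)C)cc(O[Si](C(C)C)(C(C)C)C(C)C)c1 | intermediate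
13 | [3,5-bis(triisopropylsilyloxy)phenyl]methanol | OCc1cc(O[Si](C(C)C)(C(C)C)C(C)C)cc(O[Si](C(C)C)(C(C)C)C(C)C)c1 | intermediate
14 | 1-(bromomethyl)-3,5-bis(triisopropylsilyloxy)benzene | BrCc1cc(O[Si](C(C)C)(C(C)C)C(C)C)cc(O[Si](C(C)C)(C(C)C)C(C)C)c1 | intermediate
15 | diethyl {[3,5-bis(triisopropylsilyloxy)phenyl]methyl}phosphonate | CCOP(=O)(OCC)Cc1cc(O[Si](C(C)C)(C(C)C)C(C)C)cc(O[Si](C(C)C)(C(C)C)C(C)C)c1 | intermediate
16 | [(2R,3R)-6-{(E)-2-[3,5-bis(triisopropylsilyloxy)phenyl]ethenyl}-3-[3,5-dimethoxy-4-(triisopropylsilyloxy)phenyl]-2,3-dihydro-1,4-benzodioxin-2-yl]methanol | COc1cc([C@H]2Oc3cc(/C=C/c4cc(O[Si](C(C)C)(C(C)C)C(C)C)cc(O[Si](C(C)C)(C(C)C)C(C)C)c4)ccc3O[C@@H]2CO)cc(OC)c1O[Si](C(C)C)(C(C)C)C(C)C | intermediate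
17 | 5-{(E)-2-[(2R,3R)-3-(4-hydroxy-3,5-dimethoxyphenyl)-2-(hydroxymethyl)-2,3-dihydro-1,4-benzodioxin-6-yl]ethenyl}benzene-1,3-diol | COc1cc([C@H]2Oc3cc(/C=C/c4cc(O)cc(O)c4)ccc3O[C@@H]2CO)cc(OC)c1O | target

Total step count: 11. Longest linear sequence: 7 steps (1, 2, 3, 4, 5, 10, 11).

Steps most likely to fail

1. Step 3 (Proposed new method). Several processes could defeat it:
- ionisation of the other acetal C–O bond, which would join C8 to the oxygen meta to the ester;
- poor facial discrimination in the ion pair;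
- 1,2-hydride or aryl migration, or proton loss to a persistent diazo ester, overtaking ring closure;
- erosion of enantiopurity during the base equilibration through reversible ring opening by β-elimination.

Fallback, setting out from 2, 3 and 6 and coming back at 8: aldehyde 2 is homologated with 6 under NbCl5 catalysis (Roskamp reaction, CH2Cl2, rt) to ethyl 3-[3,5-dimethoxy-4-(triisopropylsilyloxy)phenyl]-3-oxopropanoate F1. NBS with catalytic NH4OAc in Et2O brominates the active methylene to racemic ethyl 2-bromo-3-[3,5-dimethoxy-4-(triisopropylsilyloxy)phenyl]-3-oxopropanoate F2. The more acidic 4-hydroxyl of 3, the one para to the ester, is alkylated with F2 (K2CO3, acetone, 0 °C to rt) to ethyl 3-[3,5-dimethoxy-4-(triisopropylsilyloxy)phenyl]-2-[2-hydroxy-4-(methoxycarbonyl)phenoxy]-3-oxopropanoate F3. F3 is racemic, configurationally labile at C2 and in equilibrium with its cyclic hemiketal, and it already fixes the C8–O bond to the correct oxygen. Asymmetric transfer hydrogenation under dynamic kinetic resolution (RuCl[(S,S)-TsDPEN](p-cymene), HCO2H/Et3N, using the catalyst antipode that delivers 2S) should give ethyl (2S,3R)-3-[3,5-dimethoxy-4-(triisopropylsilyloxy)phenyl]-3-hydroxy-2-[2-hydroxy-4-(methoxycarbonyl)phenoxy]propanoate F4, whose C3 configuration is of no consequence. Acid-catalysed cyclisation (BF3·OEt2 cat., CH2Cl2, −20 °C) ionises the p-silyloxybenzylic alcohol, and the neighbouring phenol closes the C7–O bond anti to the ester under relay from C2, giving trans diester 8.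

2. Step 2. The exchange equilibrium may lie against the strained five-membered aryl acetal of an electron-poor catechol, and prolonged acid and heat may cause loss of the silyl group or hydrolysis of the acetal on isolation.

Fallback, setting out from 3 and 2 and coming back at 5: 3 is bis-silylated (Me3SiCl, Et3N, CH2Cl2) to methyl 3,4-bis(trimethylsilyloxy)benzoate F5. F5 is condensed with aldehyde 2 under catalytic Me3SiOTf in CH2Cl2 at −78 to −20 °C. This silyl-transfer acetalisation is made irreversible by formation of hexamethyldisiloxane, runs aprotic and cold, and gives 5 without passing through 4.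

3. Step 10. The strong base may trigger side reactions of the C9 alkoxide, cleavage or migration of aryl silyl groups, or incomplete conversion and E-selectivity.

Fallback, setting out from 10 and coming back at 16: aldehyde 10 is methylenated (Ph3PCH3Br, KOtBu, THF, 0 °C, Wittig reaction) to [(2R,3R)-3-[3,5-dimethoxy-4-(triisopropylsilyloxy)phenyl]-6-ethenyl-2,3-dihydro-1,4-benzodioxin-2-yl]methanol F6. Commercial 5-bromobenzene-1,3-diol (Oc1cc(O)cc(Br)c1) is silylated (TIPSCl, imidazole, DMF) to 1-bromo-3,5-bis(triisopropylsilyloxy)benzene F7. A Mizoroki–Heck coupling of F6 with F7 (Pd(OAc)2, P(o-tol)3, Et3N, DMF, 100 °C) should form the (E)-stilbene 16 by syn insertion and syn β-hydride elimination under only weakly basic conditions.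

Further compounds
F1 | step 3 | ethyl 3-[3,5-dimethoxy-4-(triisopropylsilyloxy)phenyl]-3-oxopropanoate | CCOC(=O)CC(=O)c1cc(OC)c(O[Si](C(C)C)(C(C)C)C(C)C)c(OC)c1
F2 | step 3 | ethyl 2-bromo-3-[3,5-dimethoxy-4-(triisopropylsilyloxy)phenyl]-3-oxopropanoate (racemic) | CCOC(=O)C(Br)C(=O)c1cc(OC)c(O[Si](C(C)C)(C(C)C)C(C)C)c(OC)c1
F3 | step 3 | ethyl 3-[3,5-dimethoxy-4-(triisopropylsilyloxy)phenyl]-2-[2-hydroxy-4-(methoxycarbonyl)phenoxy]-3-oxopropanoate (racemic) | CCOC(=O)C(Oc1ccc(C(=O)OC)cc1O)C(=O)c1cc(OC)c(O[Si](C(C)C)(C(C)C)C(C)C)c(OC)c1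
F4 | step 3 | ethyl (2S,3R)-3-[3,5-dimethoxy-4-(triisopropylsilyloxy)phenyl]-3-hydroxy-2-[2-hydroxy-4-(methoxycarbonyl)phenoxy]propanoate | CCOC(=O)[C@@H](Oc1ccc(C(=O)OC)cc1O)[C@H](O)c1cc(OC)c(O[Si](C(C)C)(C(C)C)C(C)C)c(OC)c1
F5 | step 2 | methyl 3,4-bis(trimethylsilyloxy)benzoate | COC(=O)c1ccc(O[Si](C)(C)C)c(O[Si](C)(C)C)c1
F6 | step 10 | [(2R,3R)-3-[3,5-dimethoxy-4-(triisopropylsilyloxy)phenyl]-6-ethenyl-2,3-dihydro-1,4-benzodioxin-2-yl]methanol | COc1cc([C@H]2Oc3cc(C=C)ccc3O[C@@H]2CO)cc(OC)c1O[Si](C(C)C)(C(C)C)C(C)C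
F7 | step 10 | 1-bromo-3,5-bis(triisopropylsilyloxy)benzene | Brc1cc(O[Si](C(C)C)(C(C)C)C(C)C)cc(O[Si](C(C)C)(C(C)C)C(C)C)c1
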